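**Assumption:** abyssinone VI has no stereocentres, so "single enantiomer" is taken to mean the single (E)-enone isomer shown in the SMILES.

**Retrosynthetic overview**
- Key disconnection: the C(=O)–Cα bond of the enone, made by Rh-catalysed, 2-OH-directed hydroacylation of a terminal aryl alkyne with unprotected 2,4-dihydroxybenzaldehyde. This avoids the usual Claisen–Schmidt aldol, uses no protecting groups, and sets the (E)-alkene by syn H/acyl addition.
- The alkyne partner, 4-ethynyl-2,6-diprenylphenol, comes from the aryl iodide by Sonogashira coupling and C-desilylation.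
- The aryl iodide comes from 4-iodophenol by one-pot double ortho-C-prenylation.
- No rings are formed: both benzene rings are purchased (4-iodophenol for ring B, 2,4-dihydroxybenzaldehyde for ring A).

**Route**

Step 1
Reactants: 1, 4-iodophenol; 2, prenyl bromide (1-bromo-3-methylbut-2-ene, 2.3 equiv)
Product: 3, 4-iodo-2,6-bis(3-methylbut-2-en-1-yl)phenol
Conditions: NaH (2.5 equiv), prenyl bromide added in two portions, PhMe, 0 °C → rt; the mono-prenyl phenol is recycled
Reagents that add atoms: prenyl bromide, CC(C)=CCBr (two equivalents incorporated)
Why: Ortho-selective C-alkylation of a tightly ion-paired sodium phenoxide in a non-polar solvent; the para position is blocked by iodine, the product phenol is re-deprotonated by the excess NaH and alkylated at the second ortho position, and NaH does not touch the aryl iodide.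

Step 2
Reactants: 3, 4-iodo-2,6-bis(3-methylbut-2-en-1-yl)phenol; 4, ethynyltrimethylsilane
Product: 5, 2,6-bis(3-methylbut-2-en-1-yl)-4-[(trimethylsilyl)ethynyl]phenol
Conditions: PdCl2(PPh3)2 (2 mol %), CuI (4 mol %), Et3N/THF, rt → 40 °C, Ar
Reagents that add atoms: ethynyltrimethylsilane, C#C[Si](C)(C)C
Why: Sonogashira coupling of an aryl iodide, which tolerates the free hindered phenol and the unactivated trisubstituted prenyl alkenes.

Step 3
Reactants: 5, 2,6-bis(3-methylbut-2-en-1-yl)-4-[(trimethylsilyl)ethynyl]phenol
Product: 6, 4-ethynyl-2,6-bis(3-methylbut-2-en-1-yl)phenol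
Conditions: K2CO3, MeOH (degassed), 0 °C → rt; short silica plug, used immediately
Reagents that add atoms: none
Why: Methanolysis of the C(sp)–SiMe3 bond (protodesilylation), with nothing else in the molecule reactive to K2CO3/MeOH.

Step 4
Reactants: 6, 4-ethynyl-2,6-bis(3-methylbut-2-en-1-yl)phenol (1.0 equiv, slow addition); 7, 2,4-dihydroxybenzaldehyde (1.5 equiv)
Product: 8, abyssinone VI, (E)-1-(2,4-dihydroxyphenyl)-3-[4-hydroxy-3,5-bis(3-methylbut-2-en-1-yl)phenyl]prop-2-en-1-one
Conditions: [Rh(cod)Cl]2 (2.5 mol %), dppf (5.5 mol %), Na2CO3 (10 mol %), PhMe/1,4-dioxane, 90 °C, Ar; dilute-acid work-up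
Reagents that add atoms: 2,4-dihydroxybenzaldehyde, O=Cc1ccc(O)cc1O (all atoms incorporated)
Why: Proposed new method: the closest known reaction type is Rh(I)/diphosphine-catalysed chelation-assisted intermolecular hydroacylation of alkynes with salicylaldehydes, extended here to a terminal aryl acetylene with unprotected phenols; the 2-phenoxide binds Rh and directs aldehyde C–H oxidative addition to a five-membered acyl–Rh(III)–H chelate (which suppresses decarbonylation), syn-hydrometalation places Rh on the less hindered terminal alkyne carbon, and C–C reductive elimination gives the linear enone with H and acyl cis, i.e. the (E)-chalcone, while the trisubstituted prenyl alkenes are too hindered to insert and the product's 2'-OH stays hydrogen-bonded to the ketone so it does not cyclise to the flavanone.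

**Compound list**
1 | 4-iodophenol | Oc1ccc(I)cc1 | starting material
2 | prenyl bromide (1-bromo-3-methylbut-2-ene) | CC(C)=CCBr | starting material
3 | 4-iodo-2,6-bis(3-methylbut-2-en-1-yl)phenol | CC(C)=CCc1cc(I)cc(CC=C(C)C)c1O | intermediate
4 | ethynyltrimethylsilane | C#C[Si](C)(C)C | starting material
5 | 2,6-bis(3-methylbut-2-en-1-yl)-4-[(trimethylsilyl)ethynyl]phenol | CC(C)=CCc1cc(C#C[Si](C)(C)C)cc(CC=C(C)C)c1O | intermediate
6 | 4-ethynyl-2,6-bis(3-methylbut-2-en-1-yl)phenol | C#Cc1cc(CC=C(C)C)c(O)c(CC=C(C)C)c1 | intermediate
7 | 2,4-dihydroxybenzaldehyde | O=Cc1ccc(O)cc1O | starting material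
8 | abyssinone VI | CC(C)=CCc1cc(/C=C/C(=O)c2ccc(O)cc2O)cc(CC=C(C)C)c1O | target

**Totals**
- Total steps: 4
- Longest linear sequence: 4 (from 4-iodophenol)
- Protecting groups: none

**Three steps most likely to fail, with fallbacks**

1. **Step 4 (hydroacylation).** The risks are branched regiochemistry (acyl on the aryl-bearing alkyne carbon, leading to the 2-aryl enone or an isoflavanone), alkyne oligomerisation, and interference from the acidic 4-OH of the aldehyde. Fallback: abandon the alkyne and use a Mizoroki–Heck coupling of iodide 3 with 1-[2,4-bis(methoxymethoxy)phenyl]prop-2-en-1-one (Pd(OAc)2, Et3N, DMF), which gives the (E)-enone by syn-insertion/syn-β-hydride elimination, then remove the MOM groups with HCl/MeOH at rt.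

2. **Step 1 (double ortho-C-prenylation).** The risks are competing O-prenylation, mono-alkylation and gem-dialkylated dienone, giving a low yield of 3. Fallback: two cycles of O-allylation and thermal aromatic Claisen rearrangement on 4-iodophenol to give 2,6-diallyl-4-iodophenol, then double olefin cross-metathesis with 2-methyl-2-butene (Grubbs II) to convert both allyl groups into prenyl groups.

3. **Step 3 (free alkyne 6).** The electron-rich terminal aryl alkyne with a free para-OH may oligomerise or undergo oxidative (Glaser) dimerisation on handling. Fallback: switch to a protected sequence: silylate 3 as its TIPS ether before the Sonogashira coupling, carry the alkyne as the stable aryl silyl ether through C-desilylation and hydroacylation, and remove TIPS with TBAF at the end (two extra steps).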